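**Retrosynthetic overview**
1. The tetronic acid ring is closed last, by a Dieckmann-type Claisen condensation of a methyl 2-(propanoyloxy)alkanoate that already carries the whole side chain.
2. The 3-furyl ring is brought in intact from 3-bromofuran by B-alkyl Suzuki coupling; its three-carbon tether comes from allylic oxidation and chlorination of the terminal methyl of a geranyl unit, then an allyl–vinyl Stille coupling.
3. The chain is cut sp3–sp3 between the CH2 next to the methyl stereocentre and the geranyl CH2 (alkylzinc plus geranyl chloride).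
4. Both stereocentres come from one ring: enantioselective all-cis hydrogenation of methyl 4-methylfuran-2-carboxylate, opening of the oxolane at its CH2–O bond, and Mitsunobu inversion of the carbinol with propanoic acid (cis ring becomes the syn open-chain array).
5. Ring order: oxolane (step 1, opened in step 2), then furan (attached preformed, step 8), then tetronic acid (step 9).

Assumption: all starting materials are bought; the enantiomer of the ligand for step 1 is chosen so that the (2S,4S) ring is formed.

**Step 1**
Reactants: 1 methyl 4-methylfuran-2-carboxylate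
Product: 2 methyl (2S,4S)-4-methyloxolane-2-carboxylate
Conditions: H2 (50 bar), Ru(cod)(2-methylallyl)2 (2 mol %), SINpEt·HBF4 (4 mol %, the one enantiomer that gives 2), KOtBu (5 mol %), hexane, 25 °C
Reagents that add atoms: none
Why: Proposed new method: a chiral ruthenium bis(N-heterocyclic carbene) catalyst (SINpEt = 1,3-bis[1-(naphthalen-1-yl)ethyl]imidazolin-2-ylidene) binds one face of the furan and delivers both equivalents of H2 to that face, so H-2 and H-4 end up cis and the ligand fixes the absolute sense as 2S,4S; the closest known reaction type is the Ru–NHC asymmetric hydrogenation of 2,4- and 2,5-disubstituted furans, here extended to a furan-2-carboxylate.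

**Step 2**
Reactants: 2 methyl (2S,4S)-4-methyloxolane-2-carboxylate
Product: 4 methyl (2S,4S)-5-bromo-2-hydroxy-4-methylpentanoate, via O-dimethylboryl ether 3 (not isolated)
Conditions: Me2BBr (1.5 equiv), Et3N (0.1 equiv), CH2Cl2, 0 °C to rt; then MeOH
Reagents that add atoms: dimethylboron bromide, CB(C)Br
Why: Lewis-acid ether cleavage: boron binds the ring oxygen and bromide opens the oxonium by SN2 at the primary C5 (the C2–O bond next to the ester is deactivated), so neither stereocentre is touched.

**Step 3**
Reactants: 4 methyl (2S,4S)-5-bromo-2-hydroxy-4-methylpentanoate; 5 propanoic acid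
Product: 6 methyl (2R,4S)-5-bromo-4-methyl-2-(propanoyloxy)pentanoate
Conditions: PPh3, DIAD, THF, 0 °C to rt
Reagents that add atoms: none
Why: Mitsunobu esterification: propanoate displaces the oxyphosphonium by SN2, inverting C2 from S to R (this turns the cis ring geometry into the syn 2,4-relationship of the target) and installing the acyl group for the final ring closure.

**Step 4**
Reactants: 6 methyl (2R,4S)-5-bromo-4-methyl-2-(propanoyloxy)pentanoate; 7 geranyl chloride
Product: 9 methyl (2R,4R,7E)-4,8,12-trimethyl-2-(propanoyloxy)trideca-7,11-dienoate, via alkylzinc bromide 8 (not isolated)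
Conditions: Zn dust (2 equiv), LiCl (1.5 equiv), THF, 50 °C; then 7 (1.3 equiv), CoBr2 (10 mol %), THF/NMP, −10 °C to rt
Reagents that add atoms: none
Why: LiCl-assisted zinc insertion gives an ester-tolerant alkylzinc, and cobalt-catalysed allylation of alkylzincs by primary allylic chlorides is an SN2 (alpha) substitution with retention of the E alkene, forming the sp3–sp3 C5–C6 bond; C4 keeps its geometry (its descriptor changes from S to R only through CIP ranking).

**Step 5**
Reactants: 9 methyl (2R,4R,7E)-4,8,12-trimethyl-2-(propanoyloxy)trideca-7,11-dienoate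
Product: 10 methyl (2R,4R,7E,11E)-13-hydroxy-4,8,12-trimethyl-2-(propanoyloxy)trideca-7,11-dienoate
Conditions: SeO2 (0.3 equiv), t-BuOOH (3 equiv), salicylic acid (0.1 equiv), CH2Cl2, 0 °C to rt
Reagents that add atoms: selenium dioxide, O=[Se]=O; tert-butyl hydroperoxide, CC(C)(C)OO
Why: Riley allylic oxidation under catalytic conditions (ene reaction, then [2,3]-sigmatropic shift) attacks the most accessible terminal trisubstituted alkene at the methyl trans to the chain, giving the E allylic alcohol.

**Step 6**
Reactants: 10 methyl (2R,4R,7E,11E)-13-hydroxy-4,8,12-trimethyl-2-(propanoyloxy)trideca-7,11-dienoate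
Product: 11 methyl (2R,4R,7E,11E)-13-chloro-4,8,12-trimethyl-2-(propanoyloxy)trideca-7,11-dienoate
Conditions: PPh3 (1.3 equiv), CCl4, 70 °C
Reagents that add atoms: carbon tetrachloride, ClC(Cl)(Cl)Cl
Why: Appel reaction: chloride displaces the oxyphosphonium at the primary allylic carbon by SN2, without allylic transposition or loss of alkene geometry.

**Step 7**
Reactants: 11 methyl (2R,4R,7E,11E)-13-chloro-4,8,12-trimethyl-2-(propanoyloxy)trideca-7,11-dienoate; 12 tributyl(ethenyl)stannane
Product: 13 methyl (2R,4R,7E,11E)-4,8,12-trimethyl-2-(propanoyloxy)pentadeca-7,11,14-trienoate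
Conditions: Pd2(dba)3 (2.5 mol %), P(2-furyl)3 (10 mol %), THF, 50 °C
Reagents that add atoms: none
Why: Stille coupling: oxidative addition gives a syn pi-allylpalladium that accepts the vinyl group at its unsubstituted CH2 terminus, giving the skipped triene with the 11E alkene retained.

**Step 8**
Reactants: 13 methyl (2R,4R,7E,11E)-4,8,12-trimethyl-2-(propanoyloxy)pentadeca-7,11,14-trienoate; 14 3-bromofuran
Product: 16 methyl (2R,4R,7E,11E)-15-(furan-3-yl)-4,8,12-trimethyl-2-(propanoyloxy)pentadeca-7,11-dienoate, via B-alkyl-9-BBN adduct 15 (not isolated)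
Conditions: 9-BBN (1.3 equiv), THF, 0 °C to rt; then 14, Pd(dppf)Cl2 (5 mol %), K3PO4·H2O (3 equiv), DMF, 50 °C
Reagents that add atoms: none
Why: 9-BBN hydroborates only the monosubstituted terminal alkene (anti-Markovnikov), and B-alkyl Suzuki–Miyaura coupling joins the primary alkylborane to C3 of the intact furan under mild base.

**Step 9**
Reactants: 16 methyl (2R,4R,7E,11E)-15-(furan-3-yl)-4,8,12-trimethyl-2-(propanoyloxy)pentadeca-7,11-dienoate
Product: 18 (5R)-5-[(2R,5E,9E)-13-(furan-3-yl)-2,6,10-trimethyltrideca-5,9-dien-1-yl]-4-hydroxy-3-methylfuran-2(5H)-one, via lithium tetronate 17 (not isolated)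
Conditions: LiN(SiMe3)2 (2.5 equiv), THF, −78 to 0 °C; then 1 M HCl
Reagents that add atoms: none
Why: Dieckmann-type intramolecular Claisen condensation: the propanoate enolate attacks the neighbouring methyl ester (5-exo) and loss of methoxide gives the stabilised tetronate, protonated on work-up; C2 of 16 becomes C5 (R) unchanged, and low temperature limits enolisation there.

**Compound list**
1 | methyl 4-methylfuran-2-carboxylate | COC(=O)c1cc(C)co1 | starting material
2 | methyl (2S,4S)-4-methyloxolane-2-carboxylate (cis) | COC(=O)[C@@H]1C[C@H](C)CO1 | intermediate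
3 | methyl (2S,4S)-5-bromo-2-[(dimethylboranyl)oxy]-4-methylpentanoate | COC(=O)[C@@H](OB(C)C)C[C@H](C)CBr | intermediate (not isolated)
4 | methyl (2S,4S)-5-bromo-2-hydroxy-4-methylpentanoate | COC(=O)[C@@H](O)C[C@H](C)CBr | intermediate
5 | propanoic acid | CCC(=O)O | starting material
6 | methyl (2R,4S)-5-bromo-4-methyl-2-(propanoyloxy)pentanoate | COC(=O)[C@H](OC(=O)CC)C[C@H](C)CBr | intermediate
7 | geranyl chloride, (2E)-1-chloro-3,7-dimethylocta-2,6-diene | ClC/C=C(\C)CCC=C(C)C | starting material
8 | bromo[(2S,4R)-5-methoxy-2-methyl-5-oxo-4-(propanoyloxy)pentyl]zinc | COC(=O)[C@H](OC(=O)CC)C[C@H](C)C[Zn]Br | intermediate (not isolated)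
9 | methyl (2R,4R,7E)-4,8,12-trimethyl-2-(propanoyloxy)trideca-7,11-dienoate | COC(=O)[C@H](OC(=O)CC)C[C@H](C)CC/C=C(\C)CCC=C(C)C | intermediate
10 | methyl (2R,4R,7E,11E)-13-hydroxy-4,8,12-trimethyl-2-(propanoyloxy)trideca-7,11-dienoate | COC(=O)[C@H](OC(=O)CC)C[C@H](C)CC/C=C(\C)CC/C=C(\C)CO | intermediate
11 | methyl (2R,4R,7E,11E)-13-chloro-4,8,12-trimethyl-2-(propanoyloxy)trideca-7,11-dienoate | COC(=O)[C@H](OC(=O)CC)C[C@H](C)CC/C=C(\C)CC/C=C(\C)CCl | intermediate
12 | tributyl(ethenyl)stannane | C=C[Sn](CCCC)(CCCC)CCCC | starting material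
13 | methyl (2R,4R,7E,11E)-4,8,12-trimethyl-2-(propanoyloxy)pentadeca-7,11,14-trienoate | COC(=O)[C@H](OC(=O)CC)C[C@H](C)CC/C=C(\C)CC/C=C(\C)CC=C | intermediate
14 | 3-bromofuran | Brc1ccoc1 | starting material
15 | methyl (2R,4R,7E,11E)-15-(9-borabicyclo[3.3.1]nonan-9-yl)-4,8,12-trimethyl-2-(propanoyloxy)pentadeca-7,11-dienoate | COC(=O)[C@H](OC(=O)CC)C[C@H](C)CC/C=C(\C)CC/C=C(\C)CCCB1C2CCCC1CCC2 | intermediate (not isolated)
16 | methyl (2R,4R,7E,11E)-15-(furan-3-yl)-4,8,12-trimethyl-2-(propanoyloxy)pentadeca-7,11-dienoate | COC(=O)[C@H](OC(=O)CC)C[C@H](C)CC/C=C(\C)CC/C=C(\C)CCCc1ccoc1 | intermediate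
17 | lithium (2R)-2-[(2R,5E,9E)-13-(furan-3-yl)-2,6,10-trimethyltrideca-5,9-dien-1-yl]-4-methyl-5-oxo-2,5-dihydrofuran-3-olate | CC1=C([O-])[C@@H](C[C@H](C)CC/C=C(\C)CC/C=C(\C)CCCc2ccoc2)OC1=O.[Li+] | intermediate (not isolated)
18 | (5R)-5-[(2R,5E,9E)-13-(furan-3-yl)-2,6,10-trimethyltrideca-5,9-dien-1-yl]-4-hydroxy-3-methylfuran-2(5H)-one | CC1=C(O)[C@@H](C[C@H](C)CC/C=C(\C)CC/C=C(\C)CCCc2ccoc2)OC1=O | target

**Step count**
Total steps: 9. Longest linear sequence: 9 (fully linear from 1).

**Steps most likely to fail, with fallbacks**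

Step 1 (enantio- and cis-selectivity on a furan ester is untested). The fallback sets out from 1. Hydrogenation over 5% Rh/Al2O3 (H2 5 bar, MeOH, rt) adds hydrogen to one face without a chiral ligand and gives the racemic cis ester methyl (2RS,4RS)-4-methyloxolane-2-carboxylate F1. A screened hydrolase (lipase or esterase, pH 7 buffer) then hydrolyses the (2R,4R) ester and leaves the (2S,4S) ester, which is 2; the cost is a 50% ceiling on yield.

Step 2 (the ester lowers the basicity of the ring oxygen, so boron may bind the carbonyl instead, or bromide may attack C2). The fallback sets out from 2. Brønsted-acid acetolysis with HBr (33% in AcOH, 60 °C) opens the protonated ether at the primary carbon and acetylates the freed alcohol, giving methyl (2S,4S)-2-(acetyloxy)-5-bromo-4-methylpentanoate F2. HCl in MeOH then removes the acetate by transesterification and returns to 4.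

Step 4 (the cobalt-catalysed sp3–sp3 allylation may be slow with this beta-branched zinc reagent or give some SN2' or Z product). The fallback sets out from 6 and avoids a preformed organozinc. Finkelstein exchange (NaI, acetone) gives methyl (2R,4S)-5-iodo-4-methyl-2-(propanoyloxy)pentanoate F3. A nickel-catalysed reductive cross-electrophile coupling with commercial geranyl acetate (NiCl2(dme), 4,4',4''-tri-tert-butyl-2,2':6',2''-terpyridine, Zn, THF/DMA, 40 °C) joins the alkyl radical to the less hindered allyl terminus and returns to 9; the E/Z ratio at C7 must be checked.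

**Further compounds**
F1 | step 1 | methyl (2RS,4RS)-4-methyloxolane-2-carboxylate (racemic cis) | COC(=O)[C@@H]1C[C@H](C)CO1.COC(=O)[C@H]1C[C@@H](C)CO1
F2 | step 2 | methyl (2S,4S)-2-(acetyloxy)-5-bromo-4-methylpentanoate | COC(=O)[C@@H](OC(C)=O)C[C@H](C)CBr
F3 | step 4 | methyl (2R,4S)-5-iodo-4-methyl-2-(propanoyloxy)pentanoate | COC(=O)[C@H](OC(=O)CC)C[C@H](C)CI
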